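**Plan** (locants as in the target: ring N; C5–C8 chain; C9 ketone; C9a lactam C=O; C1 carbinol; C2; C3; C10 CHEt; C11 CH–O; C12; C13 CHMe; C14 lactone C=O; C18–C21 pendant lactone; α = face of the carbocycle carrying the C1–C2 bond, β = face of the C1–O bond)

- Key cut: the C9 ketone and the C9a lactam carbonyl are linked on one side by C10–C11–C12–C1 and on the other by C8–C7–C6–C5–N. They are therefore the two ends of a former C9=C9a enamine double bond shared by a cyclohexene (C1, C9a, C9, C10, C11, C12) and an azepine (N, C5–C8, C9, C9a).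
- Further cuts, going backwards: C10–ethyl, N–C5, C11–O and C12–C13 (fused lactone), C18–O and C3–C18 (pendant lactone), C9–C8, then N–C9a and the C1–O bond, which leaves L-tyrosine (Cα, Cβ, ipso carbon = C3, C2, C1).
- Forward ring order: pyrrolidine, pendant butyrolactone, fused butyrolactone, azepine. The 11-membered ring is never closed; it appears when the bond common to the six- and seven-membered rings is cleaved.
- Stereochemistry: C3 is L-tyrosine's and sets C1 (and temporary C9a) in the aza-Michael closure. C20 is bought. C18 comes from Felkin–Anh reduction next to C3. The temporary C9 centre directs the Luche reduction to the 10α-alcohol, which is relayed to C12/C13 by the Claisen shift. C11 follows from anti iodolactonisation and C10 from organocopper addition anti to the lactone oxygen.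

Key step: step 17

Remark: N,N-dimethylpropionamide dimethyl acetal (16) is taken as a catalogue reagent; otherwise it is made in one operation from N,N-dimethylpropionamide (Me2SO4, then NaOMe).
Remark: the nitrogen configuration of N-oxide 26 and the face of dioxetane 31 are not controlled and do not matter, since both are destroyed in the next event; 26 is written without N-configuration and 31 as the β-face adduct.
Remark: the C13 configuration from step 10 rests on a transition-state argument, not on a close precedent; no later step is relied on to correct it.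

**Step 1**
Reactants: 1 N-Boc-L-tyrosine
Product: 2 spirolactone dienone, tert-butyl [(3S)-2,8-dioxo-1-oxaspiro[4.5]deca-6,9-dien-3-yl]carbamate
Conditions: PhI(OAc)2, MeNO2, 0 °C → rt
Reagents that add atoms: none
Why: Iodine(III) oxidative dearomatisation of the phenol with ipso capture by the carboxylate (spirolactonisation) should give the cyclohexadienone without touching the α-stereocentre.

**Step 2**
Reactants: 2 spirolactone dienone
Product: 4 methyl (2S,3aR,7aR)-1-Boc-3a-hydroxy-6-oxo-2,3,3a,6,7,7a-hexahydroindole-2-carboxylate (cis-fused; C3 ester, C1–OH and C9a–H on one face), via ring-opened dienone ester 3 (not isolated)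
Conditions: NaHCO3, MeOH, 40 °C
Reagents that add atoms: methanol, CO
Why: Methanolysis of the spirolactone is followed by 5-exo aza-Michael addition of the carbamate nitrogen to one of the two diastereotopic enone arms; the tether enforces cis fusion and A(1,3) strain between the C3 ester and the N-Boc group selects the arm, so C3 sets C1 and C9a.

**Step 3**
Reactants: 4 hydroxy hydroindolenone
Product: 5 C1 triethylsilyl ether of 4, methyl (2S,3aR,7aR)-1-Boc-6-oxo-3a-(triethylsilyloxy)-2,3,3a,6,7,7a-hexahydroindole-2-carboxylate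
Conditions: TESOTf, 2,6-lutidine, CH2Cl2, −78 → 0 °C
Reagents that add atoms: triethylsilyl trifluoromethanesulfonate, CC[Si](CC)(CC)OS(=O)(=O)C(F)(F)F
Why: Silyl triflate with a hindered pyridine base silylates tertiary alcohols; the TES ether is chosen because it survives base, hydride, heat and iodine yet leaves under mild acidic fluoride at the end.

**Step 4**
Reactants: 5 silyl ether enone; 6 1-chloro-4-iodobutane
Product: 7 9β-(4-chlorobutyl) enone (side chain trans to the C9a–N bond; (2S,3aR,7R,7aR) in hexahydroindole numbering)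
Conditions: LDA (1.05 equiv), THF, −78 °C; then 6, DMPU, −78 → −30 °C
Reagents that add atoms: none
Why: Kinetic α′-deprotonation (C1 is quaternary, so there is no γ-hydrogen) gives the cross-conjugated lithium dienolate, which is alkylated by the iodide end of 6 on the face anti to the neighbouring carbamate nitrogen, the chloride being left as a latent electrophile.

**Step 5**
Reactants: 7 chlorobutyl enone
Product: 8 10α-allylic alcohol (C10–OH trans to the C9 side chain, on the face of the pyrrolidine ring), C3 methyl ester
Conditions: NaBH4, CeCl3·7H2O, MeOH, −78 °C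
Reagents that add atoms: none
Why: Luche 1,2-reduction with axial hydride delivery from the β face, opposite the pyrrolidine ring, should give the 10α-alcohol trans to the C9 substituent.

**Step 6**
Reactants: 8 allylic alcohol methyl ester
Product: 9 C3 carboxylic acid
Conditions: LiOH·H2O, THF/H2O, 0 °C → rt; then dilute HCl to pH 4
Reagents that add atoms: lithium hydroxide, [Li+].[OH-]
Why: Saponification of the methyl ester; the carbamate-protected α-centre, the tertiary silyl ether and the primary chloride tolerate cold aqueous hydroxide.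

**Step 7**
Reactants: 9 carboxylic acid
Product: 10 S-ethyl thioester at C3
Conditions: EtSH, DCC, DMAP (cat.), CH2Cl2, 0 °C → rt
Reagents that add atoms: ethanethiol, CCS
Why: Carbodiimide thioesterification (Steglich type); the thiol outcompetes the hindered secondary alcohol, and an N,N-disubstituted urethane amino acid cannot racemise through an oxazolone.

**Step 8**
Reactants: 10 thioester; 11 methyl (R)-3-bromo-2-methylpropanoate
Product: 13 C18 γ-keto ester (C3–CO–CH2–CH(CH3)–CO2Me), via zinc homoenolate 12 (not isolated)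
Conditions: 11, Zn dust, I2 (cat.), DMA, 70 °C; then 10, PdCl2(PPh3)2 (cat.), toluene, rt
Reagents that add atoms: none
Why: Fukuyama coupling (Pd insertion into C–S, transmetalation with the β-zincio ester, reductive elimination) gives the ketone under neutral conditions that spare the free hydroxyl, chloride and carbamate; the centre β to zinc, the future C20, is configurationally stable.

**Step 9**
Reactants: 13 γ-keto ester
Product: 15 allylic alcohol carrying the pendant (18S,20S)-α-methyl-γ-butyrolactone, via C18 hydroxy ester 14 (not isolated)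
Conditions: L-Selectride (2.5 equiv), THF, −78 °C; aq NH4Cl; then PPTS (cat.), toluene, 40 °C
Reagents that add atoms: none
Why: Felkin–Anh reduction by the bulky borohydride anti to the C3–N bond should set (18S), and the γ-hydroxy ester then lactonises under mild acid that leaves the TES ether intact.

**Step 10**
Reactants: 15 lactone-bearing allylic alcohol; 16 N,N-dimethylpropionamide dimethyl acetal
Product: 18 C12 α-side-chain N,N-dimethylpropionamide with C10=C11 alkene, via ketene N,O-acetal 17 (not isolated)
Conditions: 16 (excess), xylenes, 140 °C, MeOH distilled off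
Reagents that add atoms: none
Why: Eschenmoser–Claisen rearrangement: the suprafacial [3,3] shift trades the α C10–O bond for an α C12–C13 bond next to quaternary C1, and because the space under the ring is filled by the cis-fused pyrrolidine, only a boat-like array with the amide carbon turned outward and the C13 methyl exo (the (E)-acetal 17, equilibrating with its (Z)-isomer) should be reachable, which places the methyl on the later convex lactone face.

**Step 11**
Reactants: 18 unsaturated amide
Product: 20 10β-iodo cis-fused lactone (C11–O α, C13 methyl on the convex face), via iminium lactone iodide 19 (not isolated)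
Conditions: I2, THF/H2O, 0 °C → rt, dark; aq Na2S2O3/NaHCO3
Reagents that add atoms: iodine, II; water, O
Why: Iodolactonisation through the amide oxygen: iodonium formation on the β face and 5-exo anti attack of the α-held amide oxygen at C11 give the cis-fused iminium lactone, hydrolysed in situ with loss of dimethylamine, so C11–O is α and C10–I is β.

**Step 12**
Reactants: 20 iodolactone
Product: 21 N-Boc lactone with C9=C10 alkene and 4-chlorobutyl on C9
Conditions: DBU, toluene, 80 °C
Reagents that add atoms: none
Why: E2 dehydroiodination: the only hydrogen antiperiplanar to the β C10–I bond is the α C9–H (C11–H is syn to iodine), so the alkene forms toward C9; temperature and time are kept moderate so that the lactone α-centres C13 and C20 are not enolised.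

**Step 13**
Reactants: 21 chloroalkene
Product: 22 corresponding 4-iodobutyl compound
Conditions: NaI, acetone, reflux
Reagents that add atoms: sodium iodide, [Na+].[I-]
Why: Finkelstein exchange, driven by precipitation of NaCl, turns the robust chloride into a reactive iodide only now, so that the next ring closure can run at room temperature.

**Step 14**
Reactants: 22 N-Boc iodide
Product: 25 tricyclic allylic amine (azepine closed, C9=C10 alkene, C9a–H β), via silyl carbamate 23 (not isolated), via amino iodide 24 (not isolated)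
Conditions: TMSOTf, 2,6-lutidine, CH2Cl2, 0 °C; MeOH, evaporate; i-Pr2NEt, MeCN (0.01 M), rt
Reagents that add atoms: none
Why: Silyl triflate cleavage of the Boc group (loss of the tert-butyl cation, then methanolysis of the silyl carbamate) spares the TES ether and both lactones, and the freed nitrogen closes the azepine by 7-exo-tet displacement of the primary iodide at room temperature, which should outrun O→N acyl transfer from the neighbouring pendant lactone.

**Step 15**
Reactants: 25 tricyclic allylic amine
Product: 26 its N-oxide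
Conditions: mCPBA (1.05 equiv), CH2Cl2, −20 °C; filtration through basic alumina
Reagents that add atoms: 3-chloroperoxybenzoic acid, OOC(=O)c1cccc(Cl)c1
Why: Peracid N-oxidation of a tertiary amine is much faster than epoxidation of the trisubstituted, oxygen-deactivated alkene, and the N-oxide is kept cold to avoid [2,3]-Meisenheimer rearrangement.

**Step 16**
Reactants: 26 N-oxide; 27 ethylmagnesium bromide
Product: 30 tetrasubstituted C9=C9a enamine with 10β-ethyl, via conjugated iminium trifluoroacetate 28 (not isolated), via ethylcopper 29 (not isolated)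
Conditions: TFAA, CH2Cl2, −78 → 0 °C, evaporate; then EtCu (from 27 and CuBr·SMe2, THF/Me2S, −45 °C), THF, −78 °C; NH4Cl/NH3 (pH 9) work-up
Reagents that add atoms: none
Why: Polonovski–Potier reaction followed by organocopper conjugate addition: O-trifluoroacetylation and loss of the allylic, α-amino C9a hydrogen give the conjugated iminium ion, and ethylcopper adds at C10 (C9a is fully substituted and flanked by quaternary C1) from the β face, anti to the C11–O bond of the α-fused lactone, which sets C10 and gives the enamine directly.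

**Step 17**
Reactants: 30 enamine
Product: 32 11-membered keto-lactam, C1 triethylsilyl ether, via 1,2-dioxetane 31 (not isolated)
Conditions: O2, tetraphenylporphyrin (cat.), visible light, CH2Cl2, −78 °C; then warm to rt in the dark
Reagents that add atoms: dioxygen, O=O
Why: The nucleophilic enamine carbon C9 attacks singlet oxygen, the peroxy-iminium zwitterion closes onto C9a to dioxetane 31, and [2+2] cycloreversion on warming releases the C9 ketone and the C9a lactam carbonyl in one event. The closest known reaction type is the dye-sensitised photooxygenative cleavage of enamines to ketone plus amide, the aliphatic relative of the oxidative scission of ring-fused indoles. No ring is closed by bond formation: the 11-membered ring appears because the bond common to the cyclohexene and the azepine is removed, so no medium-ring cyclisation is needed. No stereocentre is created; C1, C12, C11 and C10, all set on the rigid six-membered ring, are carried over unchanged, and the cold neutral medium protects C10, now the α-centre of a β-acyloxy ketone. The step needs [2+2] scission rather than the ene reaction at the C8 or C10 hydrogens: a fully substituted, nitrogen-conjugated ring alkene favours the zwitterion/dioxetane path, quaternary C1 allows no other enamine isomer, and the only oxidisable nitrogen becomes an inert lactam in the same event.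

**Step 18**
Reactants: 32 silylated keto-lactam
Product: 33 target CNP0221273.1
Conditions: HF·pyridine, pyridine/THF, 0 °C → rt
Reagents that add atoms: none
Why: Buffered, weakly acidic fluoride desilylation frees the tertiary C1 alcohol without basic conditions that would epimerise C10 or eliminate the β-acyloxy ketone.

**Compound list**
1 | N-Boc-L-tyrosine | CC(C)(C)OC(=O)N[C@@H](Cc1ccc(O)cc1)C(=O)O | starting material
2 | tert-butyl [(3S)-2,8-dioxo-1-oxaspiro[4.5]deca-6,9-dien-3-yl]carbamate | CC(C)(C)OC(=O)N[C@H]1CC2(C=CC(=O)C=C2)OC1=O | intermediate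
3 | methyl (S)-2-(Boc-amino)-3-(1-hydroxy-4-oxocyclohexa-2,5-dien-1-yl)propanoate | CC(C)(C)OC(=O)N[C@@H](CC1(O)C=CC(=O)C=C1)C(=O)OC | intermediate (not isolated)
4 | methyl (2S,3aR,7aR)-1-Boc-3a-hydroxy-6-oxo-2,3,3a,6,7,7a-hexahydroindole-2-carboxylate | O=C1C=C[C@]2(O)C[C@@H](C(=O)OC)N(C(=O)OC(C)(C)C)[C@@H]2C1 | intermediate
5 | C1 triethylsilyl ether of 4 | O=C1C=C[C@]2(O[Si](CC)(CC)CC)C[C@@H](C(=O)OC)N(C(=O)OC(C)(C)C)[C@@H]2C1 | intermediate
6 | 1-chloro-4-iodobutane | ClCCCCI | starting material
7 | 9β-(4-chlorobutyl) enone | O=C1C=C[C@]2(O[Si](CC)(CC)CC)C[C@@H](C(=O)OC)N(C(=O)OC(C)(C)C)[C@@H]2[C@H]1CCCCCl | intermediate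
8 | 10α-allylic alcohol, C3 methyl ester | O[C@@H]1C=C[C@]2(O[Si](CC)(CC)CC)C[C@@H](C(=O)OC)N(C(=O)OC(C)(C)C)[C@@H]2[C@H]1CCCCCl | intermediate
9 | 10α-allylic alcohol, C3 carboxylic acid | O[C@@H]1C=C[C@]2(O[Si](CC)(CC)CC)C[C@@H](C(=O)O)N(C(=O)OC(C)(C)C)[C@@H]2[C@H]1CCCCCl | intermediate
10 | 10α-allylic alcohol, C3 S-ethyl thioester | O[C@@H]1C=C[C@]2(O[Si](CC)(CC)CC)C[C@@H](C(=O)SCC)N(C(=O)OC(C)(C)C)[C@@H]2[C@H]1CCCCCl | intermediate
11 | methyl (R)-3-bromo-2-methylpropanoate | BrC[C@H](C)C(=O)OC | starting material
12 | (R)-(3-methoxy-2-methyl-3-oxopropyl)zinc bromide | Br[Zn]C[C@H](C)C(=O)OC | intermediate (not isolated)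
13 | C18 γ-keto ester | O[C@@H]1C=C[C@]2(O[Si](CC)(CC)CC)C[C@@H](C(=O)C[C@H](C)C(=O)OC)N(C(=O)OC(C)(C)C)[C@@H]2[C@H]1CCCCCl | intermediate
14 | (18S)-hydroxy ester | O[C@@H]1C=C[C@]2(O[Si](CC)(CC)CC)C[C@@H]([C@@H](O)C[C@H](C)C(=O)OC)N(C(=O)OC(C)(C)C)[C@@H]2[C@H]1CCCCCl | intermediate (not isolated)
15 | allylic alcohol with pendant (18S,20S)-α-methyl-γ-butyrolactone | O[C@@H]1C=C[C@]2(O[Si](CC)(CC)CC)C[C@@H]([C@@H]3C[C@H](C)C(=O)O3)N(C(=O)OC(C)(C)C)[C@@H]2[C@H]1CCCCCl | intermediate
16 | N,N-dimethylpropionamide dimethyl acetal (1,1-dimethoxy-N,N-dimethylpropan-1-amine) | CCC(OC)(OC)N(C)C | starting material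
17 | (E)-ketene N,O-acetal on the C10 oxygen | C/C=C(\N(C)C)O[C@@H]1C=C[C@]2(O[Si](CC)(CC)CC)C[C@@H]([C@@H]3C[C@H](C)C(=O)O3)N(C(=O)OC(C)(C)C)[C@@H]2[C@H]1CCCCCl | intermediate (not isolated)
18 | C12 α-side-chain N,N-dimethylpropionamide, C10=C11 alkene | C1=C[C@H]([C@H](C)C(=O)N(C)C)[C@]2(O[Si](CC)(CC)CC)C[C@@H]([C@@H]3C[C@H](C)C(=O)O3)N(C(=O)OC(C)(C)C)[C@@H]2[C@H]1CCCCCl | intermediate
19 | cis-fused iminium lactone iodide (C14=N+Me2), 10β-iodo | I[C@@H]1[C@H](CCCCCl)[C@H]2N(C(=O)OC(C)(C)C)[C@@H](C[C@@]2(O[Si](CC)(CC)CC)[C@@H]3[C@H]1OC(=[N+](C)C)[C@H]3C)[C@@H]4C[C@H](C)C(=O)O4.[I-] | intermediate (not isolated)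
20 | 10β-iodo cis-fused lactone | I[C@@H]1[C@H](CCCCCl)[C@H]2N(C(=O)OC(C)(C)C)[C@@H](C[C@@]2(O[Si](CC)(CC)CC)[C@@H]3[C@H]1OC(=O)[C@H]3C)[C@@H]4C[C@H](C)C(=O)O4 | intermediate
21 | N-Boc lactone, C9=C10 alkene, 4-chlorobutyl on C9 | C1=C(CCCCCl)[C@H]2N(C(=O)OC(C)(C)C)[C@@H](C[C@@]2(O[Si](CC)(CC)CC)[C@@H]3[C@H]1OC(=O)[C@H]3C)[C@@H]4C[C@H](C)C(=O)O4 | intermediate
22 | N-Boc lactone, C9=C10 alkene, 4-iodobutyl on C9 | C1=C(CCCCI)[C@H]2N(C(=O)OC(C)(C)C)[C@@H](C[C@@]2(O[Si](CC)(CC)CC)[C@@H]3[C@H]1OC(=O)[C@H]3C)[C@@H]4C[C@H](C)C(=O)O4 | intermediate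
23 | N-(trimethylsilyloxycarbonyl) iodide | C1=C(CCCCI)[C@H]2N(C(=O)O[Si](C)(C)C)[C@@H](C[C@@]2(O[Si](CC)(CC)CC)[C@@H]3[C@H]1OC(=O)[C@H]3C)[C@@H]4C[C@H](C)C(=O)O4 | intermediate (not isolated)
24 | secondary amino iodide | C1=C(CCCCI)[C@H]2N[C@@H](C[C@@]2(O[Si](CC)(CC)CC)[C@@H]3[C@H]1OC(=O)[C@H]3C)[C@@H]4C[C@H](C)C(=O)O4 | intermediate (not isolated)
25 | tricyclic allylic amine, C9=C10 alkene | C1=C2CCCCN3[C@H]2[C@@](O[Si](CC)(CC)CC)(C[C@H]3[C@@H]4C[C@H](C)C(=O)O4)[C@@H]5[C@H]1OC(=O)[C@H]5C | intermediate
26 | N-oxide of 25 (N-configuration not assigned) | C1=C2CCCC[N+]3([O-])[C@H]2[C@@](O[Si](CC)(CC)CC)(C[C@H]3[C@@H]4C[C@H](C)C(=O)O4)[C@@H]5[C@H]1OC(=O)[C@H]5C | intermediate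
27 | ethylmagnesium bromide | CC[Mg]Br | starting material
28 | conjugated iminium trifluoroacetate (N+=C9a–C9=C10) | C1=C2CCCC[N+]3=C2[C@@](O[Si](CC)(CC)CC)(C[C@H]3[C@@H]4C[C@H](C)C(=O)O4)[C@@H]5[C@H]1OC(=O)[C@H]5C.[O-]C(=O)C(F)(F)F | intermediate (not isolated)
29 | ethylcopper (as its MgBr2/Me2S complex) | CC[Cu] | intermediate (not isolated)
30 | tetrasubstituted C9=C9a enamine, 10β-ethyl | CC[C@@H]1C2=C3N(CCCC2)[C@H]([C@@H]4C[C@H](C)C(=O)O4)C[C@@]3(O[Si](CC)(CC)CC)[C@@H]5[C@H]1OC(=O)[C@H]5C | intermediate
31 | 9,9a-dioxetane (β-face adduct drawn) | CC[C@@H]1[C@@]2(OO3)CCCCN4[C@@]23[C@@](O[Si](CC)(CC)CC)(C[C@H]4[C@@H]5C[C@H](C)C(=O)O5)[C@@H]6[C@H]1OC(=O)[C@H]6C | intermediate (not isolated)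
32 | 11-membered keto-lactam, C1 triethylsilyl ether | CC[C@@H]1C(=O)CCCCN2C(=O)[C@@](O[Si](CC)(CC)CC)(C[C@H]2[C@@H]2C[C@H](C)C(=O)O2)[C@@H]2[C@H]1OC(=O)[C@H]2C | intermediate
33 | CNP0221273.1 | CC[C@@H]1C(=O)CCCCN2C(=O)[C@@](O)(C[C@H]2[C@@H]2C[C@H](C)C(=O)O2)[C@@H]2[C@H]1OC(=O)[C@H]2C | target

**Step count:** 18 steps in total. The longest linear sequence is 18 steps, from N-Boc-L-tyrosine (1); all other building blocks are purchased and used directly.

**Steps most likely to fail**

1. Step 16. The trifluoroacetylated N-oxide may lose a different α-hydrogen or rearrange, the organocopper may add at C9a or merely be protonated, and the enamine may hydrolyse on work-up. The fallback sets out from iodolactone 20 and comes back at enamine 30. It installs the ethyl group by radical chemistry before the nitrogen is freed.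
   - Giese addition of the C10 radical to phenyl vinyl sulfone (Bu3SnH, AIBN, benzene, 80 °C) should give the 10β-(2-phenylsulfonylethyl) lactone F1, the radical being trapped anti to the cis-fused lactone.
   - Reductive desulfonylation (Na/Hg, Na2HPO4, MeOH/THF, −20 °C) should give the 10β-ethyl chloride F2.
   - Halide exchange as in step 13 should give the 10β-ethyl iodide F3.
   - Carbamate removal and ring closure as in step 14 should give the saturated tricyclic amine F4.
   - mCPBA should give its N-oxide F5.
   - Polonovski–Potier elimination (TFAA, CH2Cl2, −78 °C, then Et3N) should remove the ring-fusion hydrogen at C9a, which unlike C3–H is not deactivated by a β-oxygen; loss of the C9 proton from the iminium ion (C1 is quaternary) then gives 30.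

2. Step 10. The [3,3] shift may be too slow on the hindered α face so that the ketene acetal eliminates to a diene, or C13 control may erode if the less populated (E)-acetal does not carry the reaction. The fallback sets out from allylic alcohol 15 and comes back at iodolactone 20. In the ynamine (Ficini–Claisen) variant, 1-(diethylamino)propyne in toluene at 80 → 110 °C adds the alcohol to the keteniminium ion anti to its methyl group. The (E)-ketene N,O-acetal is thus formed kinetically and at lower temperature, and should rearrange to the C12 N,N-diethylpropionamide F6 with the C12/C13 configuration of 18. Iodolactonisation as in step 11, with loss of diethylamine, then gives 20.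

3. Step 17. The peroxy zwitterion may divert into ene hydroperoxidation at the C8 or C10 hydrogens, or the enamine may be lost by hydrolysis or over-oxidation before cleavage. The fallback sets out from enamine 30 and comes back at keto-lactam 32. Ozonolysis in the dark (O3, CH2Cl2, −78 °C; then Me2S) cleaves the same double bond by 1,3-dipolar cycloaddition and cycloreversion, a path with no ene channel; no new compound is made (F0).

**Further compounds**
F1 | step 16 | 10β-(2-phenylsulfonylethyl) cis-fused lactone, N-Boc, 9β-(4-chlorobutyl) | O=S(=O)(c1ccccc1)CC[C@@H]1[C@H](CCCCCl)[C@H]2N(C(=O)OC(C)(C)C)[C@@H](C[C@@]2(O[Si](CC)(CC)CC)[C@@H]3[C@H]1OC(=O)[C@H]3C)[C@@H]4C[C@H](C)C(=O)O4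
F2 | step 16 | 10β-ethyl cis-fused lactone, N-Boc, 9β-(4-chlorobutyl) | CC[C@@H]1[C@H](CCCCCl)[C@H]2N(C(=O)OC(C)(C)C)[C@@H](C[C@@]2(O[Si](CC)(CC)CC)[C@@H]3[C@H]1OC(=O)[C@H]3C)[C@@H]4C[C@H](C)C(=O)O4
F3 | step 16 | 10β-ethyl cis-fused lactone, N-Boc, 9β-(4-iodobutyl) | CC[C@@H]1[C@H](CCCCI)[C@H]2N(C(=O)OC(C)(C)C)[C@@H](C[C@@]2(O[Si](CC)(CC)CC)[C@@H]3[C@H]1OC(=O)[C@H]3C)[C@@H]4C[C@H](C)C(=O)O4
F4 | step 16 | saturated tricyclic amine (9α-H, 9aβ-H, 10β-ethyl) | CC[C@@H]1[C@@H]2CCCCN3[C@H]2[C@@](O[Si](CC)(CC)CC)(C[C@H]3[C@@H]4C[C@H](C)C(=O)O4)[C@@H]5[C@H]1OC(=O)[C@H]5C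
F5 | step 16 | N-oxide of F4 (N-configuration not assigned) | CC[C@@H]1[C@@H]2CCCC[N+]3([O-])[C@H]2[C@@](O[Si](CC)(CC)CC)(C[C@H]3[C@@H]4C[C@H](C)C(=O)O4)[C@@H]5[C@H]1OC(=O)[C@H]5C
F6 | step 10 | C12 α-side-chain N,N-diethylpropionamide, C10=C11 alkene | C1=C[C@H]([C@H](C)C(=O)N(CC)CC)[C@]2(O[Si](CC)(CC)CC)C[C@@H]([C@@H]3C[C@H](C)C(=O)O3)N(C(=O)OC(C)(C)C)[C@@H]2[C@H]1CCCCCl
F0 | step 17 | none | none
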